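(Readings and results were computed for substances that don't exist; the scatter is artificial.)

The trap is to trust each reading of the open intermediate on its own: the scatter is 1 percentage point, and the plateau of the north run averages 2.58 %.

| setting | north-west | south-west | north | epsilon | delta | theta |
|---|---|---|---|---|---|---|
| substrate | 0.050 M | 0.050 M | 0.050 M | 0.050 M | 0.050 M | 0.050 M |
| partner | 0.95 equiv | 0.95 equiv | 0.95 equiv | 0.950 equiv | 0.950 equiv | 0.950 equiv |
| protic impurity | 0.015 M | 0.015 M | 0.015 M | 0.0150 M | 0.0150 M | 0.0150 M |
| capture agent | 2.5 mM | 2.5 mM | 2.5 mM | 2.50 mM | 2.50 mM | 2.50 mM |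
| free catalyst | 0.5 mol% | 0.5 mol% | 0.5 mol% | 0.5 mol% | 0.5 mol% | 0.5 mol% |
| second catalyst | 3.8 mol% | 9.2 mol% | 17 mol% | 5 mol% | 10 mol% | 20 mol% |
| remark | run made earlier | run made earlier | run made earlier |  |  |  |
| time |  |  |  | 50 min | 50 min | 50 min |

- north-west (time / min: open intermediate / %, target / %): 8.00: 7.2, 5.3; 15.0: 8.5, 13.2; 20.0: 7.7, 18.3; 30.0: 8.4, 28.7; 40.0: 8.3, 38.0
- south-west (time / min: open intermediate / %, target / %): 3.00: 1.4, 1.3; 5.00: 3.6, 4.7; 10.0: 4.3, 11.8; 20.0: 3.8, 27.5; 40.0: 3.5, 46.6
- north (time / min: open intermediate / %, target / %): 3.00: 2.0, 3.1; 5.00: 1.7, 6.9; 10.0: 4.0, 16.3; 20.0: 1.9, 27.6; 40.0: 2.7, 48.2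

(standard deviation of a reading: 1 percentage point)

- "hardly changes" means that all values lie within two and a half points (for a concentration: within two and a half percent of the largest)

- amount of open intermediate at the end, in percent of the substrate charged for epsilon, delta, theta, in this order
- how that number moves from the first to the last of them (falls all the way / falls, then rises / rises, then falls / rises all the way / hardly changes)

I follow one substrate molecule up the ladder of times. The first rung is its wait in the open form, which I read as stock over flow into target. In the north run, with the flow taken over the last two readings, that is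

wait = 2.50 min

The north-west run, with its plateau readings averaging 8.22 % and the flow taken over the last three readings, gives

wait = 8.35 min

The next rung is supply. At 40.0 min, open intermediate plus target averages 49.1 % over the earlier runs, with readings of 46.3 % at 3.8 mol% and 50.9 % at 17 mol%. Read as a first-order decay, this gives

supply time = 59.2 min

Both waits are shorter than the supply time, so the stock follows the flow, a quasi-steady state, and the plateaus stand early. If I take the flow as common and the wait as inversely proportional to loading, the stock times the loading should hold still:

x · L = H, with x the open fraction of the charge and L the second catalyst as a fraction of it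

north-west 0.312 %, south-west 0.356 %, north 0.439 %

mean H = 0.369 %

This mean is my holding number, and I leave the spread to the scatter. The last rung is the end of the run, 10.0 min past the last reading, which is less than the supply time. The plateaus look flat, so I carry H unchanged:

x = H / L = 7.37 %, 3.69 %, 1.84 %

The forecast gives 6.3 %, 3.2 %, 1.9 %, so that the number falls all the way, on the ground that “that consumption scales roughly with second catalyst”. Its first point is lower than mine, but the direction is the same.

Epsilon, delta and theta end at 7.16 %, 3.76 % and 1.94 %, so the number falls all the way.

partner + catalyst intermediate → second catalyst + target (k = 32.7 M⁻¹ min⁻¹); partner + protic impurity → quenched reagent (k = 0.854 M⁻¹ min⁻¹); substrate + free catalyst ⇌ free catalyst + open intermediate (K = 0.760, k = 80.6 M⁻¹ min⁻¹); open intermediate + capture agent → trapped intermediate (k = 0.198 M⁻¹ min⁻¹); second catalyst + open intermediate ⇌ catalyst intermediate (K = 170 M⁻¹, k = 182 M⁻¹ min⁻¹); substrate + partner → uncatalysed product (k = 0.0430 M⁻¹ min⁻¹) In epsilon at 18.2 min, the forward step of open intermediate onto second catalyst has a half-life of 2.0 min, far shorter than the 50 min of the run. The holding number of epsilon at the end comes to 0.358 %, against my 0.369 %. Divided by the 20 mol% of theta, that epsilon value gives 1.79 %, and theta stands at 1.94 %.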